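## Structural features

- Ring A is a pentasubstituted benzene of the phloroacetophenone type. C8 carries the acetyl group and is flanked by the hydrogen-bonded phenol O7–H and by the ring oxygen O1 on C8a; C6–H is the only aromatic hydrogen.
- Ring B is a 3,4-dihydro-2H-pyran fused at C4a–C8a. It holds a fully substituted C2 (gem-dimethyl, bonded to O1), the only stereocentre C3 (R, secondary OH) directly beside it, and a benzylic C4H2.
- The third phenolic oxygen (on C5, para to the acetyl) carries an (E)-geranyl chain. This allylic aryl ether ionises in acid, undergoes [3,3] shift on strong heating, and its two trisubstituted alkenes react with every electrophilic oxidant (peracids, dioxiranes, OsO4, hypochlorite) and with hydrogenation catalysts.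
- Further fragile groups are the o-hydroxyaryl methyl ketone (Dakin-type oxidation, aldol reactions at the acetyl CH3) and the acidic chelated phenol.
- Hidden symmetry: without C2–C4, ring A is a 4-O-geranyl-2,6-dihydroxyacetophenone in which O1/C4a and O7/C6 are equivalent. Annulation of ring B onto this diphenol therefore has no regiochemical choice.
- The real difficulty is chemoselectivity, not complexity: C3–O must be created enantioselectively, next to quaternary C2, in a molecule whose side chain holds the alkenes most reactive toward electrophilic oxygen.
- The key step exploits the C3=C4 bond of a 2H-chromene precursor. It is the only alkene conjugated to ring A, hence the only one that can accept a nucleophilic boryl-copper reagent, because only there is the resulting C4–Cu bond benzylic.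

## Logic of the disconnections

**8 ⇒ 7.** The C3–O bond is cut and replaced by a C3–B bond. A secondary boronic ester is oxidised to the alcohol with retention, so the stereochemical problem moves to a C–B bond-forming step that can be nucleophilic instead of electrophilic. The forward step needs an oxidant that spares two trisubstituted alkenes and the o-hydroxyaryl ketone.

**7 ⇒ 6 (key disconnection).** The C3–B and C4–H bonds are cut, leading back to the achiral, flat chromene 6, which already holds every carbon of the target and the geranyl ether. In one sentence: the single stereocentre is created by a ligand-controlled nucleophilic boryl-copper addition to the ring B alkene of fully assembled, achiral 6. The gain is the removal of the only stereocentre and of every protecting group, since no electrophilic oxidant is needed anywhere. The forward step must choose C3=C4 over the two side-chain alkenes, put boron on C3 and not on C4, and distinguish the two faces of the alkene by the catalyst alone.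

**6 ⇒ 3 + 4 (through 5).** The O1–C2 and C4–C4a bonds are cut, so ring B becomes a formal [3+3] union of a 1,3-C,O-dinucleophile with a five-carbon enal. The hindered tertiary aryl ether bond O1–C2 is then formed intramolecularly by a pericyclic closure of 5 and not by substitution at a tertiary carbon. Because 3 is symmetric and its para oxygen is blocked, only one regioisomer can form. The forward step must stop after one annulation and stay below the temperature at which the geranyl ether rearranges.

**3 ⇒ 1 + 2.** The O–C1′ bond of the geranyl ether is cut. The 4-OH of 1 is the only hydroxyl that is not hydrogen-bonded to the acetyl group and is the most acidic. This leaves two commercial materials. The forward step must favour O- over C-alkylation and mono- over bis-alkylation.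

## Other disconnections considered

Alternative 1: Cut O1–C2 (the first route that comes to mind). The forward key step is the 6-endo opening of the enantioenriched epoxide A1 by the neighbouring phenol oxygen at the tertiary carbon; A1 would come from Shi epoxidation of the C-prenyl phenol A2. A dioxirane epoxidises all trisubstituted alkenes alike, so the geranyl chain cannot be present. The oxygen on C5 then needs a placeholder (benzyl in A1 and A2) and the route needs two extra steps for its removal and replacement. C-prenylation of the phloroglucinol nucleus to reach A2 is expected to give O/C and mono/bis mixtures, and the closure has a 5-exo/6-endo ambiguity that is resolved only under acid. The chosen plan has no placeholder, no such ambiguity and fewer steps.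

Alternative 2: Cut C4–C4a at the ketone oxidation level. The forward key step is the Rh2(OAc)4-catalysed decomposition of diazoketone A3, in which the carbenoid attacks the only free ortho position of ring A to give chroman-3-one A4; an enantioselective Corey–Bakshi–Shibata reduction would then set C3. A3 requires an intermolecular tertiary ether formation at a chelated, hindered phenol, followed by several functional group steps that end with diazomethane. The electrophilic rhodium carbenoid would meet two electron-rich alkenes, which is the same chemoselectivity problem in another form. The final reduction would have to distinguish two ketones. The plan is longer and its stereocentre is set no more simply than in the chosen route.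

Alternative 3: Cut C4–C4a with the stereocentre imported. The forward key step is an intramolecular Friedel–Crafts opening of the terminal epoxide of aryl ether A5, in which ring A attacks the CH2 terminus (6-endo) and the configuration of the epoxide CH carbon becomes C3 unchanged. No dependable method attaches a tertiary carbinol that carries an intact enantiopure epoxide to a chelated phenol oxygen: ionising conditions open the epoxide, and SN2 displacement at a tertiary carbon is not available. The Lewis acid needed for the closure would also ionise the geranyl ether, and competing 5-exo attack at the epoxide CH carbon would scramble C3. The difficulty is moved into the precursor, not removed.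

Key step: step 3

Assumption: (R,R)-QuinoxP* is written for step 3 on the assumption that it delivers boron to the face that gives (3R)-7. The sense of induction on this substrate cannot be predicted with certainty; if the first run gives (3S), (S,S)-QuinoxP* is used with no other change.

## Route

Step 1
Reactants: 1 1-(2,4,6-trihydroxyphenyl)ethan-1-one (phloroacetophenone, dried); 2 geranyl bromide, (2E)-1-bromo-3,7-dimethylocta-2,6-diene
Product: 3 1-[4-{[(2E)-3,7-dimethylocta-2,6-dien-1-yl]oxy}-2,6-dihydroxyphenyl]ethan-1-one
Conditions: K2CO3 (1.1 equiv), acetone, 56 °C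
Reagents that add atoms: none
Why: Williamson ether synthesis; the 4-OH is para to the acetyl group and not hydrogen-bonded, so it is the most acidic and the only one deprotonated by one equivalent of weak base, and its phenoxide should displace the primary allylic bromide by SN2 without touching the E alkene.

Step 2
Reactants: 3 1-[4-{[(2E)-3,7-dimethylocta-2,6-dien-1-yl]oxy}-2,6-dihydroxyphenyl]ethan-1-one; 4 3-methylbut-2-enal (prenal)
Product: 6 1-[5-{[(2E)-3,7-dimethylocta-2,6-dien-1-yl]oxy}-7-hydroxy-2,2-dimethyl-2H-chromen-8-yl]ethan-1-one, via o-quinone methide 5 (not isolated)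
Conditions: 4 (1.1 equiv), ethylenediammonium diacetate (20 mol %), toluene, 110 °C
Reagents that add atoms: none
Why: Formal [3+3] annulation: Knoevenagel-type attack of the ring carbon between OH and O-geranyl on the iminium ion of 4 and loss of the amine should give 5, whose oxa-6π electrocyclisation forms O1–C2 and restores aromaticity; the symmetry of 3 and the blocked para oxygen allow only one regioisomer.

Step 3
Reactants: 6 1-[5-{[(2E)-3,7-dimethylocta-2,6-dien-1-yl]oxy}-7-hydroxy-2,2-dimethyl-2H-chromen-8-yl]ethan-1-one
Product: 7 1-[(3R)-5-{[(2E)-3,7-dimethylocta-2,6-dien-1-yl]oxy}-7-hydroxy-2,2-dimethyl-3-(4,4,5,5-tetramethyl-1,3,2-dioxaborolan-2-yl)-3,4-dihydro-2H-chromen-8-yl]ethan-1-one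
Conditions: CuCl (10 mol %), (R,R)-QuinoxP* (11 mol %), NaOtBu (20 mol %), B2pin2 (1.5 equiv), MeOH (4 equiv), THF, 0 °C to rt
Reagents that add atoms: bis(pinacolato)diboron, CC1(C)OB(OC1(C)C)B1OC(C)(C)C(C)(C)O1
Why: This is an enantioselective copper-catalysed protoboration of a cyclic vinylarene: CuCl, NaOtBu and the bisphosphine give L*Cu–OtBu, which B2pin2 converts into the nucleophilic L*Cu–Bpin. Syn insertion of C3=C4 into the Cu–B bond should put boron on C3 and copper on benzylic C4, where ring A stabilises the C–Cu bond; the reverse orientation lacks this stabilisation and would place copper beta to O1. Methanol then cleaves the C4–Cu bond to C4–H and returns L*Cu–OMe, which re-enters the cycle with B2pin2. The closest known reaction type is the enantioselective boryl-cupration and protonation of indenes, 1,2-dihydronaphthalenes and N-acyl-1,2-dihydroquinolines, which gives the homobenzylic boronates. No ring is closed; the step forms the C3–B and C4–H bonds on the preformed ring B. C3 is the only new stereocentre and is set by the chiral ligand alone, which selects one of the two enantiotopic faces of the flat alkene, the substrate having no bias because C2 carries two identical methyl groups. The step needs site selectivity against the two geranyl alkenes, and the substrate secures it: only C3=C4 is conjugated to an arene, and L*Cu–Bpin does not add to unactivated trisubstituted alkenes, in contrast to every electrophilic oxidant. The acetyl group is shielded by two ortho substituents and by the hydrogen bond to O7–H, and the acidic phenol should act only as an additional proton source.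

Step 4
Reactants: 7 1-[(3R)-5-{[(2E)-3,7-dimethylocta-2,6-dien-1-yl]oxy}-7-hydroxy-2,2-dimethyl-3-(4,4,5,5-tetramethyl-1,3,2-dioxaborolan-2-yl)-3,4-dihydro-2H-chromen-8-yl]ethan-1-one
Product: 8 1-[(3R)-5-{[(2E)-3,7-dimethylocta-2,6-dien-1-yl]oxy}-3,7-dihydroxy-2,2-dimethyl-3,4-dihydro-2H-chromen-8-yl]ethan-1-one
Conditions: NaBO3·4H2O (4 equiv), THF/H2O 1:1, 0 °C to rt
Reagents that add atoms: sodium perborate tetrahydrate, [Na+].[Na+].O[B-]1(O)OO[B-](O)(O)OO1
Why: Oxidation of a secondary boronic ester: the peroxoborate adds to boron and C3 migrates from boron to oxygen with retention, so (3R)-7 should give (3R)-8; the nucleophilic, mildly basic oxidant does not epoxidise electron-rich alkenes and should be too mild for Dakin-type attack on the hindered, chelated acetyl group at room temperature.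

## Compound list

1 | 1-(2,4,6-trihydroxyphenyl)ethan-1-one (phloroacetophenone) | CC(=O)c1c(O)cc(O)cc1O | starting material
2 | geranyl bromide, (2E)-1-bromo-3,7-dimethylocta-2,6-diene | BrC/C=C(\C)CCC=C(C)C | starting material
3 | 1-[4-{[(2E)-3,7-dimethylocta-2,6-dien-1-yl]oxy}-2,6-dihydroxyphenyl]ethan-1-one | CC(=O)c1c(O)cc(OC/C=C(\C)CCC=C(C)C)cc1O | intermediate
4 | 3-methylbut-2-enal (prenal) | CC(C)=CC=O | starting material
5 | (6Z)-2-acetyl-5-{[(2E)-3,7-dimethylocta-2,6-dien-1-yl]oxy}-3-hydroxy-6-(3-methylbut-2-en-1-ylidene)cyclohexa-2,4-dien-1-one (o-quinone methide) | CC(=O)C1=C(O)C=C(OC/C=C(\C)CCC=C(C)C)/C(=C/C=C(C)C)C1=O | intermediate (not isolated)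
6 | 1-[5-{[(2E)-3,7-dimethylocta-2,6-dien-1-yl]oxy}-7-hydroxy-2,2-dimethyl-2H-chromen-8-yl]ethan-1-one | CC(=O)c1c(O)cc(OC/C=C(\C)CCC=C(C)C)c2c1OC(C)(C)C=C2 | intermediate
7 | 1-[(3R)-5-{[(2E)-3,7-dimethylocta-2,6-dien-1-yl]oxy}-7-hydroxy-2,2-dimethyl-3-(4,4,5,5-tetramethyl-1,3,2-dioxaborolan-2-yl)-3,4-dihydro-2H-chromen-8-yl]ethan-1-one | CC(=O)c1c(O)cc(OC/C=C(\C)CCC=C(C)C)c2c1OC(C)(C)[C@H](B3OC(C)(C)C(C)(C)O3)C2 | intermediate
8 | 1-[(3R)-5-{[(2E)-3,7-dimethylocta-2,6-dien-1-yl]oxy}-3,7-dihydroxy-2,2-dimethyl-3,4-dihydro-2H-chromen-8-yl]ethan-1-one | CC(=O)c1c(O)cc(OC/C=C(\C)CCC=C(C)C)c2c1OC(C)(C)[C@H](O)C2 | target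

## Step count and least certain steps

Total step count: 4. Longest linear sequence: 4 steps (1 → 3 → 6 → 7 → 8). No protecting group is used.

**Step 3 (key step).** Several processes could defeat it:
- slow boryl-cupration, because the three oxygen donors of ring A destabilise the C4–Cu bond and boron must bond to C3 beside quaternary C2;
- capture of the catalyst by the acidic phenol as a copper aryloxide that returns to Cu–B only slowly;
- SN2′ boryl substitution at the allylic aryl ether, with loss of the geranyl chain;
- insufficient facial discrimination.

The fallback uses an electrophilic, epoxide-based way of setting C3, so the geranyl chain has to come last. It sets out from 1 and returns to the route at 8: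
- Alkylation of 1 with benzyl bromide and K2CO3 in acetone should give 1-[4-(benzyloxy)-2,6-dihydroxyphenyl]ethan-1-one F1.
- Annulation with 4 under the conditions of step 2 should give 1-[5-(benzyloxy)-7-hydroxy-2,2-dimethyl-2H-chromen-8-yl]ethan-1-one F2.
- Jacobsen epoxidation of this cis-disubstituted chromene should give 1-[(3R,4R)-5-(benzyloxy)-3,4-epoxy-7-hydroxy-2,2-dimethyl-3,4-dihydro-2H-chromen-8-yl]ethan-1-one F3. The conditions are (R,R)-N,N′-bis(3,5-di-tert-butylsalicylidene)-1,2-cyclohexanediaminomanganese chloride, (R,R)-(salen)MnCl, with mCPBA and N-methylmorpholine N-oxide in CH2Cl2 at −78 °C.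
- Hydrogenation (H2, Pd/C, EtOAc with a trace of Et3N) should cleave the benzylic C4–O bond and the benzyl ether while leaving C3–O untouched, giving 1-[(3R)-3,5,7-trihydroxy-2,2-dimethyl-3,4-dihydro-2H-chromen-8-yl]ethan-1-one F4.
- Alkylation of the only non-chelated phenol of F4 with 2 and K2CO3 in acetone should give 8.

**Step 2.** A second annulation with 4 at the remaining hydroxyl/C–H pair, aldol condensation of 4 at the acetyl methyl group, and slow [3,3] rearrangement of the geranyl ether on prolonged heating are the likely losses. The fallback attaches exactly one five-carbon unit to oxygen before any C–C bond is formed; it sets out from 3 and returns at 6: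
- Copper-catalysed etherification of 3 with 2-methylbut-3-yn-2-yl methyl carbonate (CuCl2 5 mol %, DBU, MeCN, 0 °C) should give 1-[4-{[(2E)-3,7-dimethylocta-2,6-dien-1-yl]oxy}-2-hydroxy-6-[(2-methylbut-3-yn-2-yl)oxy]phenyl]ethan-1-one F5.
- Heating F5 in toluene at 110–130 °C should trigger the aromatic propargyl Claisen rearrangement to the only free ortho carbon, a 1,5-hydrogen shift to 5, and electrocyclisation to 6.

**Step 1.** C-alkylation at the ring carbons of the ambident phloroglucinol phenoxide and a second O-alkylation would lower the yield of 3. The fallback is a Mitsunobu etherification of 1 with geraniol (PPh3, diisopropyl azodicarboxylate, THF, 0 °C). It engages only the most acidic 4-OH and never exposes a free phenoxide to an allylic halide. It sets out from 1 and returns at 3, and it makes no new compound (F0).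

## Further compounds

F1 | step 3 | 1-[4-(benzyloxy)-2,6-dihydroxyphenyl]ethan-1-one | CC(=O)c1c(O)cc(OCc2ccccc2)cc1O
F2 | step 3 | 1-[5-(benzyloxy)-7-hydroxy-2,2-dimethyl-2H-chromen-8-yl]ethan-1-one | CC(=O)c1c(O)cc(OCc3ccccc3)c2c1OC(C)(C)C=C2
F3 | step 3 | 1-[(3R,4R)-5-(benzyloxy)-3,4-epoxy-7-hydroxy-2,2-dimethyl-3,4-dihydro-2H-chromen-8-yl]ethan-1-one | CC(=O)c1c(O)cc(OCc3ccccc3)c2c1OC(C)(C)[C@@H]4O[C@H]24
F4 | step 3 | 1-[(3R)-3,5,7-trihydroxy-2,2-dimethyl-3,4-dihydro-2H-chromen-8-yl]ethan-1-one | CC(=O)c1c(O)cc(O)c2c1OC(C)(C)[C@H](O)C2
F5 | step 2 | 1-[4-{[(2E)-3,7-dimethylocta-2,6-dien-1-yl]oxy}-2-hydroxy-6-[(2-methylbut-3-yn-2-yl)oxy]phenyl]ethan-1-one | CC(=O)c1c(O)cc(OC/C=C(\C)CCC=C(C)C)cc1OC(C)(C)C#C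
F0 | step 1 | none | none
A1 | alternative 1 | 1-[4-(benzyloxy)-3-{[(2R)-3,3-dimethyloxiran-2-yl]methyl}-2,6-dihydroxyphenyl]ethan-1-one | CC(=O)c1c(O)cc(OCc2ccccc2)c(C[C@H]3OC3(C)C)c1O
A2 | alternative 1 | 1-[4-(benzyloxy)-2,6-dihydroxy-3-(3-methylbut-2-en-1-yl)phenyl]ethan-1-one | CC(=O)c1c(O)cc(OCc2ccccc2)c(CC=C(C)C)c1O
A3 | alternative 2 | 3-[2-acetyl-5-{[(2E)-3,7-dimethylocta-2,6-dien-1-yl]oxy}-3-hydroxyphenoxy]-1-diazo-3-methylbutan-2-one | CC(=O)c1c(O)cc(OC/C=C(\C)CCC=C(C)C)cc1OC(C)(C)C(=O)C=[N+]=[N-]
A4 | alternative 2 | 8-acetyl-5-{[(2E)-3,7-dimethylocta-2,6-dien-1-yl]oxy}-7-hydroxy-2,2-dimethyl-2H-chromen-3(4H)-one | CC(=O)c1c(O)cc(OC/C=C(\C)CCC=C(C)C)c2c1OC(C)(C)C(=O)C2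
A5 | alternative 3 | 1-[4-{[(2E)-3,7-dimethylocta-2,6-dien-1-yl]oxy}-2-hydroxy-6-({2-[(2R)-oxiran-2-yl]propan-2-yl}oxy)phenyl]ethan-1-one | CC(=O)c1c(O)cc(OC/C=C(\C)CCC=C(C)C)cc1OC(C)(C)[C@H]2CO2
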